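**Strategy**

Ring B of the target, the lactone O1–C2–C3–C4–C5 of the 1,7-dioxaspiro[4.4]nonane, holds a vicinal diol at C3 and C4, so both carbons can be carbonyl carbons in a precursor. The route rests on closing ring B through the C3–C4 bond by a carbene-catalysed intramolecular crossed benzoin reaction: a glyoxylate ester on the C5 oxygen is the umpoled donor, an α-keto tert-butyl ester on C5 the acceptor. One operation builds ring B and the C4 carbinol; hydride reduction in the same flask sets C3. The precursor is the ring A γ-lactone carrying both dicarbonyl arms at its α-carbon.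

Key step: step 7

Remark: locants follow the 1,7-dioxaspiro[4.4]nonane numbering of the target (ring B: O1, C2, C3, C4, C5; ring A: C5, C6, O7, C8, C9); the antipode of the triazolium salt named in step 7 is a proposal, and its mirror image is the first recourse if the pairing with the substrate proves mismatched.

**Route**

Step 1
Reactants: 1 9-bromonon-1-ene; 2 (R)-epichlorohydrin
Product: 5 (2R)-2-(dec-9-en-1-yl)oxirane, via non-8-en-1-ylmagnesium bromide 3 (not isolated), via (2R)-1-chlorododec-11-en-2-ol 4 (not isolated)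
Conditions: Mg, THF, rt; CuI (5 mol%), 2, THF, −40 to 0 °C; dilute aq HCl quench; then NaOH, Et2O/H2O, rt
Reagents that add atoms: none
Why: Copper-catalysed SN2 opening of the epoxide of 2 at its CH2 terminus by the Grignard reagent, then Williamson-type closure of the chlorohydrin with NaOH, should give the new epoxide without touching the stereocentre, which is carried over from the chiral pool.

Step 2
Reactants: 5 (2R)-2-(dec-9-en-1-yl)oxirane; 6 tert-butyl acetate
Product: 9 (5R)-5-(dec-9-en-1-yl)oxolan-2-one, via diethylaluminium enolate 7 (not isolated), via tert-butyl (4R)-4-hydroxytetradec-13-enoate 8 (not isolated)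
Conditions: 6, LiN(iPr)2, THF, −78 °C; Et2AlCl; 5, −78 °C to rt; aq HCl work-up; then TsOH·H2O (cat.), toluene, 60 °C
Reagents that add atoms: none
Why: The diethylaluminium ester enolate should open the terminal epoxide at its CH2 carbon (SN2 epoxide alkylation) and the γ-hydroxy ester lactonises under acid catalysis with loss of tert-butanol, the carbinol stereocentre (future C8) remaining untouched.

Step 3
Reactants: 9 (5R)-5-(dec-9-en-1-yl)oxolan-2-one; 10 di-tert-butyl oxalate
Product: 11 tert-butyl (2Z)-2-[(5R)-5-(dec-9-en-1-yl)-2-oxooxolan-3-ylidene]-2-hydroxyacetate (enol form of the α-oxalyl lactone)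
Conditions: LiN(SiMe3)2 (2.2 equiv), THF, −78 °C; 10, −78 to 0 °C; aq HCl
Reagents that add atoms: none
Why: Crossed Claisen condensation of the lactone lithium enolate with the non-enolisable oxalate diester, driven to completion by deprotonation of the product, which should be obtained as its chelated enol.

Step 4
Reactants: 11 tert-butyl (2Z)-2-[(5R)-5-(dec-9-en-1-yl)-2-oxooxolan-3-ylidene]-2-hydroxyacetate
Product: 12 tert-butyl 2-[(3S,5R)-5-(dec-9-en-1-yl)-3-hydroxy-2-oxooxolan-3-yl]-2-oxoacetate
Conditions: KN(SiMe3)2 (1.05 equiv), THF, −78 °C; 2-(phenylsulfonyl)-3-phenyloxaziridine, −78 to −40 °C; AcOH quench at −78 °C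
Reagents that add atoms: 2-(phenylsulfonyl)-3-phenyloxaziridine, O=S(=O)(c1ccccc1)N1OC1c1ccccc1
Why: Davis oxaziridine hydroxylation of the potassium enolate, in which the bulky oxidant should attack the planar exocyclic enolate from the ring face opposite the C5 decenyl chain (1,3-induction in the γ-lactone), setting the tertiary (3S) carbinol that becomes C5 of the target.

Step 5
Reactants: 12 tert-butyl 2-[(3S,5R)-5-(dec-9-en-1-yl)-3-hydroxy-2-oxooxolan-3-yl]-2-oxoacetate; 13 bromoacetyl bromide
Product: 14 tert-butyl 2-[(3S,5R)-3-(2-bromoacetoxy)-5-(dec-9-en-1-yl)-2-oxooxolan-3-yl]-2-oxoacetate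
Conditions: pyridine, CH2Cl2, 0 °C to rt
Reagents that add atoms: none
Why: Ester formation at the hindered tertiary alcohol with the highly reactive acyl bromide under pyridine buffering, which avoids the strong base that could trigger an α-ketol shift.

Step 6
Reactants: 14 tert-butyl 2-[(3S,5R)-3-(2-bromoacetoxy)-5-(dec-9-en-1-yl)-2-oxooxolan-3-yl]-2-oxoacetate
Product: 16 tert-butyl 2-[(3S,5R)-5-(dec-9-en-1-yl)-2-oxo-3-(2-oxoacetoxy)oxolan-3-yl]-2-oxoacetate, via nitrate ester 15 (not isolated)
Conditions: AgNO3, MeCN, rt, dark; filter, concentrate; anhydrous NaOAc, DMSO, rt; azeotropic drying with toluene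
Reagents that add atoms: silver nitrate, [Ag+].[O-][N+](=O)[O-]
Why: Kornblum oxidation by way of the nitrate ester: silver-assisted SN2 displacement of bromide by nitrate, then acetate-induced elimination of nitrite from the α-carbon, should unveil the glyoxylate aldehyde without an oxidant that would touch the terminal alkene.

Step 7
Reactants: 16 tert-butyl 2-[(3S,5R)-5-(dec-9-en-1-yl)-2-oxo-3-(2-oxoacetoxy)oxolan-3-yl]-2-oxoacetate
Product: 18 tert-butyl (3R,4R,5S,8R)-8-(dec-9-en-1-yl)-3,4-dihydroxy-2,6-dioxo-1,7-dioxaspiro[4.4]nonane-4-carboxylate, via 3-oxo spirodilactone 17 (not isolated)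
Conditions: (5aS,10bR)-2-(pentafluorophenyl)-5a,10b-dihydro-4H,6H-indeno[2,1-b][1,2,4]triazolo[4,3-d][1,4]oxazinium tetrafluoroborate (15 mol%), iPr2NEt (15 mol%), 4 Å molecular sieves, CH2Cl2 (0.02 M), rt; then AcOH, NaBH(OAc)3, −20 °C
Reagents that add atoms: none
Why: The triazolylidene adds to the glyoxylate aldehyde (future C3) and proton transfer gives the Breslow intermediate, an acyl-anion equivalent that attacks the neighbouring α-keto ester carbonyl (future C4), after which release of the carbene leaves the 3-keto lactone 17; this is the intramolecular aldehyde–ketone crossed benzoin reaction, a union of two carbonyl carbons by polarity reversal. Ring B closes in a 5-exo-trig mode, and because the nucleophilic C=C of the Breslow intermediate is exocyclic to the forming ring, the stereoelectronic penalty of a 5-enolendo ester-enolate aldol is avoided. The C4 carbinol centre is set under catalyst control by the aminoindanol-derived carbene, which must deliver C3 to the ketone face that leaves the C4 hydroxyl cis to the ring A carbonyl (C6) and the ester cis to C9. Chemoselectivity needs only the aldehyde to act as donor and the ketone as acceptor; the substrate secures this because the ketone is non-enolisable, activated by its ester and held five atoms away, while high dilution suppresses intermolecular homo-benzoin coupling. The C3 centre is then set in the same flask: NaBH(OAc)3 exchanges onto the C4 hydroxyl and delivers hydride to the very electrophilic C3 ketone from that face, which is also the face remote from the bulky tert-butyl ester, so the C3 hydroxyl should end trans to the C4 hydroxyl.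

Step 8
Reactants: 18 tert-butyl (3R,4R,5S,8R)-8-(dec-9-en-1-yl)-3,4-dihydroxy-2,6-dioxo-1,7-dioxaspiro[4.4]nonane-4-carboxylate
Product: 19 (3R,4R,5S,8R)-8-(dec-9-en-1-yl)-3,4-dihydroxy-2,6-dioxo-1,7-dioxaspiro[4.4]nonane-4-carboxylic acid (CNP0281847.1)
Conditions: CF3CO2H/CH2Cl2 (1:4), 0 °C to rt
Reagents that add atoms: none
Why: Acidolysis of the tert-butyl ester (E1 loss of 2-methylpropene) should free the C4 carboxylic acid while both γ-lactones, the two hydroxyl groups and the terminal alkene survive the brief exposure to dilute acid.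

**Compound list**

1 | 9-bromonon-1-ene | C=CCCCCCCCBr | starting material
2 | (R)-epichlorohydrin | ClC[C@H]1CO1 | starting material
3 | non-8-en-1-ylmagnesium bromide | C=CCCCCCCC[Mg]Br | intermediate (not isolated)
4 | (2R)-1-chlorododec-11-en-2-ol | C=CCCCCCCCC[C@@H](O)CCl | intermediate (not isolated)
5 | (2R)-2-(dec-9-en-1-yl)oxirane | C=CCCCCCCCC[C@@H]1CO1 | intermediate
6 | tert-butyl acetate | CC(=O)OC(C)(C)C | starting material
7 | diethylaluminium enolate of tert-butyl acetate | C=C(O[Al](CC)CC)OC(C)(C)C | intermediate (not isolated)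
8 | tert-butyl (4R)-4-hydroxytetradec-13-enoate | C=CCCCCCCCC[C@@H](O)CCC(=O)OC(C)(C)C | intermediate (not isolated)
9 | (5R)-5-(dec-9-en-1-yl)oxolan-2-one | C=CCCCCCCCC[C@@H]1CCC(=O)O1 | intermediate
10 | di-tert-butyl oxalate | CC(C)(C)OC(=O)C(=O)OC(C)(C)C | starting material
11 | tert-butyl (2Z)-2-[(5R)-5-(dec-9-en-1-yl)-2-oxooxolan-3-ylidene]-2-hydroxyacetate | C=CCCCCCCCC[C@@H]1C/C(=C(/O)C(=O)OC(C)(C)C)C(=O)O1 | intermediate
12 | tert-butyl 2-[(3S,5R)-5-(dec-9-en-1-yl)-3-hydroxy-2-oxooxolan-3-yl]-2-oxoacetate | C=CCCCCCCCC[C@@H]1C[C@@](C(=O)C(=O)OC(C)(C)C)(O)C(=O)O1 | intermediate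
13 | bromoacetyl bromide | BrCC(=O)Br | starting material
14 | tert-butyl 2-[(3S,5R)-3-(2-bromoacetoxy)-5-(dec-9-en-1-yl)-2-oxooxolan-3-yl]-2-oxoacetate | C=CCCCCCCCC[C@@H]1C[C@@](C(=O)C(=O)OC(C)(C)C)(OC(=O)CBr)C(=O)O1 | intermediate
15 | tert-butyl 2-[(3S,5R)-5-(dec-9-en-1-yl)-3-[2-(nitrooxy)acetoxy]-2-oxooxolan-3-yl]-2-oxoacetate | C=CCCCCCCCC[C@@H]1C[C@@](C(=O)C(=O)OC(C)(C)C)(OC(=O)CO[N+](=O)[O-])C(=O)O1 | intermediate (not isolated)
16 | tert-butyl 2-[(3S,5R)-5-(dec-9-en-1-yl)-2-oxo-3-(2-oxoacetoxy)oxolan-3-yl]-2-oxoacetate | C=CCCCCCCCC[C@@H]1C[C@@](C(=O)C(=O)OC(C)(C)C)(OC(=O)C=O)C(=O)O1 | intermediate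
17 | tert-butyl (4S,5S,8R)-8-(dec-9-en-1-yl)-4-hydroxy-2,3,6-trioxo-1,7-dioxaspiro[4.4]nonane-4-carboxylate | C=CCCCCCCCC[C@@H]1C[C@@]2(OC(=O)C(=O)[C@]2(O)C(=O)OC(C)(C)C)C(=O)O1 | intermediate (not isolated)
18 | tert-butyl (3R,4R,5S,8R)-8-(dec-9-en-1-yl)-3,4-dihydroxy-2,6-dioxo-1,7-dioxaspiro[4.4]nonane-4-carboxylate | C=CCCCCCCCC[C@@H]1C[C@@]2(OC(=O)[C@H](O)[C@]2(O)C(=O)OC(C)(C)C)C(=O)O1 | intermediate
19 | (3R,4R,5S,8R)-8-(dec-9-en-1-yl)-3,4-dihydroxy-2,6-dioxo-1,7-dioxaspiro[4.4]nonane-4-carboxylic acid | C=CCCCCCCCC[C@@H]1C[C@@]2(OC(=O)[C@H](O)[C@]2(O)C(=O)O)C(=O)O1 | target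

**Step count and risks**

Total step count: 8. Longest linear sequence: 8 steps (from 1 to 19).

Steps most likely to fail:

Step 7. The catalyst may fail to override the facial bias of the spiro centre at the ketone (mismatched pairing), giving the C4 epimer. Further risks are hydration of the glyoxylate or acyl transfer of this activated ester to the carbene, either of which would stall formation of the Breslow intermediate. Fallback: setting out from 16, a reductive ketyl–carbonyl (pinacol) cyclisation with SmI2 in THF at −78 °C would form the same C3–C4 bond. Trivalent samarium bridging the C4 ketyl oxygen and the ring A lactone carbonyl should fix C4 as required, and bridging of both ketyl oxygens should give the cis-diol tert-butyl (3S,4R,5S,8R)-8-(dec-9-en-1-yl)-3,4-dihydroxy-2,6-dioxo-1,7-dioxaspiro[4.4]nonane-4-carboxylate F1. Oxidation of its secondary hydroxyl with Dess–Martin periodinane would come back to the route at 17, now isolated, and the hydroxyl-directed NaBH(OAc)3 reduction of step 7 then gives 18.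

Step 4. Facial discrimination of the exocyclic enolate rests only on 1,3-induction from the decenyl-bearing carbon and may be modest. The tertiary alkoxide formed under basic conditions may also undergo an α-ketol shift or retro-Claisen cleavage. Fallback: setting out from 11, stereocontrol is moved from the substrate to a chiral Lewis acid under neutral conditions. This means hydroxylation of the enol with racemic 2-(phenylsulfonyl)-3-(4-nitrophenyl)oxaziridine catalysed by Ni(ClO4)2·6H2O and the matched antipode of the bis(oxazoline) ligand DBFOX-Ph in CH2Cl2 at rt. It comes back to the route at 12 and makes no new compound (F0).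

Step 6. The activated glyoxylate ester may be lost by acyl cleavage or hydrolysis under the acetate/DMSO conditions, or it may be trapped as a hydrate or cyclic hemiketal that is slow to enter step 7. Fallback: setting out from 12, the tertiary alcohol is acylated with (tert-butyldimethylsilyloxy)acetyl chloride (pyridine, DMAP, CH2Cl2) to give tert-butyl 2-[(3S,5R)-3-{2-[(tert-butyldimethylsilyl)oxy]acetoxy}-5-(dec-9-en-1-yl)-2-oxooxolan-3-yl]-2-oxoacetate F2. Desilylation with HF·pyridine in THF gives the glycolate tert-butyl 2-[(3S,5R)-5-(dec-9-en-1-yl)-3-(2-hydroxyacetoxy)-2-oxooxolan-3-yl]-2-oxoacetate F3. Dess–Martin oxidation under anhydrous, non-basic conditions then comes back to the route at 16, bypassing steps 5 and 6.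

Further compounds
F1 | step 7 | tert-butyl (3S,4R,5S,8R)-8-(dec-9-en-1-yl)-3,4-dihydroxy-2,6-dioxo-1,7-dioxaspiro[4.4]nonane-4-carboxylate | C=CCCCCCCCC[C@@H]1C[C@@]2(OC(=O)[C@@H](O)[C@]2(O)C(=O)OC(C)(C)C)C(=O)O1
F0 | step 4 | none | none
F2 | step 6 | tert-butyl 2-[(3S,5R)-3-{2-[(tert-butyldimethylsilyl)oxy]acetoxy}-5-(dec-9-en-1-yl)-2-oxooxolan-3-yl]-2-oxoacetate | C=CCCCCCCCC[C@@H]1C[C@@](C(=O)C(=O)OC(C)(C)C)(OC(=O)CO[Si](C)(C)C(C)(C)C)C(=O)O1
F3 | step 6 | tert-butyl 2-[(3S,5R)-5-(dec-9-en-1-yl)-3-(2-hydroxyacetoxy)-2-oxooxolan-3-yl]-2-oxoacetate | C=CCCCCCCCC[C@@H]1C[C@@](C(=O)C(=O)OC(C)(C)C)(OC(=O)CO)C(=O)O1
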